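(The constants used here are assumed; what happens was integrated by code.)

The nucleophile cannot stay at its charge in this flask. It binds protons more tightly than the buffer base does, so each substitution costs two units of it: one becomes target and one is protonated.

electrophile 14 mM; nucleophile 2.50 equiv; buffer base 1.00 equiv; buffer acid 0.100 equiv; protic impurity 0.280 mM; time 30 h

    nucleophile + protic impurity → quenched reagent (k1 = 100 M⁻¹ h⁻¹)
    buffer acid ⇌ buffer base + acid, settled at all times (K2 = 6.3 × 10⁻⁵ M)
    electrophile + nucleophile → acid + target + leaving group (k3 = 0.61 M⁻¹ h⁻¹)
    electrophile + target ⇌ idle adduct, settled at all times (K4 = 31 M⁻¹)
    protonated nucleophile ⇌ nucleophile + acid, settled at all times (K5 = 1.0 × 10⁻⁹ M)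
    electrophile + leaving group → side product (k6 = 2.7 M⁻¹ h⁻¹)

- part of the electrophile that has reacted at 30 h
- pH of the solution at 30 h

I carry the exposure 0.640: the rate constant of substitution times the charged nucleophile concentration times the time, which is the exponent of a pseudo-first-order decay of the electrophile. I reckon the rest as corrections to it, in fractions of the electrophile charge:

- reacted by exposure alone: 0.473
- target: 0.377
- side product: 0.114
- electrophile bound in idle adduct: 0.0702

The first row overstates the nucleophile, which starts at 2.40 once it has taken the buffer acid's proton and then falls by twice the target. The protic impurity makes no difference to the conversion. The second row therefore uses mean nucleophile 1.93 and mean electrophile 0.764. In the third row, leaving group ramps up from nothing and meets the electrophile with the larger constant. The fourth row holds the balance at free electrophile 0.527. Summing the last three rows, I commit to 56.1%. Protonated nucleophile 0.477 against free nucleophile 1.65 gives pH 9.54.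

The forecast gives 53% (50% to 56%) and pH 9.56 (9.5 to 9.62), holding that the nucleophile "takes up both the buffer acid and each proton released". My conversion stands higher.

The flask gives 53.2% and pH 9.56.

The exposure is one comparison of times: the charged half-life of electrophile by substitution, 32 h, is longer than the run of 30 h, and it has grown to 49 h at the asked time. Moved singly, an electrophile charge of 12.2 mM or 16.1 mM, or a nucleophile charge of 2.16 equiv or 2.89 equiv, shifts the conversion by 5 points, which puts it outside the forecast's range. In the same flask read at 12 h, the exposure is 0.256, and the same rows give 28.0%. The computed result there is 27.1%.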